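The numbers of this flask stand for no real mixture, and the outcome is calculated.

You should size the scavenger from a balance on released group: what the chain releases, less what idle adduct and free released group hold at the end.

starting material 0.26 M; coupling partner 0.338 M; initiator 26 mM; time 20 s

    2 first chain carrier → ended chains A (k1 = 4 × 10⁸ M⁻¹ s⁻¹)
    2 second chain carrier → ended chains B (k2 = 3.3 × 10⁶ M⁻¹ s⁻¹)
    starting material + released group ⇌ idle adduct, settled at all times (K3 = 8.3 M⁻¹)
    coupling partner + first chain carrier → product + second chain carrier (k4 = 29000 M⁻¹ s⁻¹)
    starting material + second chain carrier → released group + first chain carrier (k5 = 13000 M⁻¹ s⁻¹)
    initiator → 2 initiating radical (k6 = 0.038 s⁻¹)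
    starting material + initiating radical → capped initiator + first chain carrier (k7 = 3.6 × 10⁵ M⁻¹ s⁻¹)
    scavenger + released group → scavenged by-product (k8 = 31 M⁻¹ s⁻¹)
    first chain carrier → ended carrier (k9 = 160 s⁻¹)

- the concentration of scavenger at which the part of the starting material that has reacted at 20 s is just 80%, in M

- percent here means starting material units held: one ended chains A counts as two
- what is said of released group includes idle adduct
- two of one species on the left: rate k times its square, two consumed each time
- the amount of scavenger is what is sought; it is there from the start
- what has gone from starting material into another species counts as reacted, even if it can come back
- run time (flask): 20 s

- Idle adduct counts as reacted, so the target means 0.0520 M of free starting material at 20 s, with 0.208 M gone from it.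
- The adduct step is fast and stays at balance, so its equilibrium constant 8.3 M⁻¹ times free starting material gives 2.16 at the charge and 0.432 at the target.
- Call this the holding ratio, idle adduct per free released group at balance. A ratio of one is the zero of the scale, where the two are equal. Above it, idle adduct is the resting state of the released group.
- At the target the ratio puts 30.1% of the surviving released group in idle adduct.
- The scavenger removes released group, so it lowers the adduct, and with it the part reacted.
- My own reckoning starts from the initiator, which gives 0.0277 M of initiating radical in 20 s. If each radical takes one starting material, 0.180 M remains for the chain and the adduct.
- That amount must equal the chain turnover plus 30.1% of what the scavenger leaves of that turnover. I stop here, because the turnover needs the radical levels through the run, so I give no scavenger figure.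
- The forecast gives 0.085 M of scavenger, on this ground: “Scavenging is fast, so the scavenger acts as a titrant”.
- The simulation gives 0.0921 M, and the forecast stands within the tolerance.
- In this flask, the step that makes product had 16% of its turnover behind it by 2.00 s and half by 7.20 s, while 84.8% of the scavenger was still free at 2.00 s. At 10.0 s, 51.0% of the starting material was used, which puts the holding ratio at 1.06, close to even, and at 20.0 s free released group had a half-life of 150 min against the scavenger. In the flask with half the starting material the ratio opens at 1.08, and with 98.7% reacted at the end of that run it reads 0.0141.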